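All runs were generated by integration from invented constants, and the scatter is random.

In the first 6.00 min the ash readings show product made at a mean 0.0150 min⁻¹ as a share of the charge, which at this charge is a turnover frequency of 150 min⁻¹ per enzyme.

all flasks: substrate 0.10 M

| flask | enzyme | remark | time |
|---|---|---|---|
| ash | 10 µM | the very flask that is asked about, followed so far |  |
| birch | 15 µM | run made earlier |  |
| flask | 10 µM |  | 80 min |

ash run (percent of the substrate charged)

| time / min | product / % | substrate / % |
|---|---|---|
| 6.00 | 9 | 91 |
| 10.0 | 14 | 85 |
| 20.0 | 15 | 80 |
| 30.0 | 20 | 81 |
| 50.0 | 24 | 75 |
| 80.0 | 20 | 79 |

birch run (percent of the substrate charged)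

| time / min | product / % | substrate / % |
|---|---|---|
| 2.50 | 8 | 90 |
| 5.00 | 17 | 84 |
| 8.00 | 25 | 76 |
| 10.0 | 26 | 76 |
| 12.0 | 27 | 71 |
| 15.0 | 32 | 72 |

- what is taken out of product is counted as made
- additions bring no volume worth counting

- epsilon: change nothing and wait 80 min more
- beta: at 80 min take out 90% of the product then present, then wait 80 min
- eta: at 80 min add enzyme, 100% of the amount charged, then wait 80 min
- zeta: at 80 min add substrate, 50.0% of the amount charged, then wait 80 min

- product, in percent of the substrate first charged, at 80 min
- what to do for the largest gain in product; "none" if nothing gains more than 2 percentage points (epsilon / beta / eta / zeta / none)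
- product present, with what was taken out counted in, in percent of the substrate first charged, after epsilon
- product present, with what was taken out counted in, in percent of the substrate first charged, after eta

From 30.0 min on, the ash readings are flat within a scatter of 2 percentage points per reading, so the curve can be replaced by their mean, 21.3%, with an error of 1.2 points from the scatter. This gives the quantity to carry: the turnover number N 2130, the product made per enzyme charged over its working life. At this substrate charge, the estimate of the final product is N times charged [enzyme] over charged [substrate].

The time scales form a ladder. At that reading, one turnover takes 0.00667 min. The working life, N divided by the turnover rate, is 14.2 min, a reading as rough as the first point. At the early rate, the substrate would last 66.7 min, longer than that life. So the ash flask stalls with substrate present, and 80 min lies 5.63 working lives after its start.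

The rule gives the birch flask an estimate of 32.0%; its last reading, at 15.0 min, is 32%, with no later reading to show a stall. My own reckoning is therefore 21.3% now, no gain from waiting, removal or more substrate, and 42.7% after eta.

The forecast gives 21.5%, eta, 22% after epsilon and 44% after eta: “Only fresh enzyme helps”.

The simulation gives 21.1%, eta as best with a gain of 27 points, 21.1% after epsilon and 48.0% after eta.

    substrate + enzyme → product + enzyme, rate k1*[substrate]*[enzyme]/(1 + ([substrate]/Km1)) (2.78 mM, k = 1.27 × 10⁵ L mol⁻¹ min⁻¹)
    substrate + enzyme → spent catalyst A (k = 1.53 L mol⁻¹ min⁻¹)
    enzyme → spent catalyst B (k = 0.0256 min⁻¹)

The ash flask ends at 80 min with 79% of its substrate free, and its enzyme stands at 0%, with 84.2% as spent catalyst A and 15.8% as spent catalyst B. The main reason product stops there is the denominator term in [substrate] of the making of product: the run without that term reaches >99.9% against 21.1%. The ash flask's computed turnover number is 2110, and the enzyme added in eta makes 2690 per enzyme, more than N.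

For a neighbour, the same flask with 2.5 × 10⁻⁶ M of enzyme, N gives 5.33%. The computed result is 4.91%.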